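In a one-step world where substrate meets reagent, with the equivalents held, the fraction of the charge turned per minute rises in proportion to the charge. That is your hunch for this flask, which holds twice the charge of beta.

| setting | beta | epsilon | flask |
|---|---|---|---|
| substrate | 0.34 M | 0.51 M | 0.68 M |
| reagent in the second phase | 1.1 equiv | 1.1 equiv | 1.10 equiv |
| remark | run made earlier | run made earlier |  |
| time |  |  | 8.0 min |
| volume of the second phase over the first |  |  | 1.0 |

| run | time / min | target / % | substrate / % |
|---|---|---|---|
| beta | 0.833 | 0.2 | 99.8 |
| beta | 1.33 | 2.1 | 97.7 |
| beta | 2.50 | 3.9 | 96.5 |
| beta | 5.00 | 9.6 | 89.8 |
| beta | 10.0 | 17.6 | 81.2 |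
| epsilon | 0.833 | 1.5 | 98.4 |
| epsilon | 2.50 | 5.0 | 93.7 |
| epsilon | 4.00 | 10.2 | 89.6 |
| epsilon | 6.00 | 15.1 | 82.8 |
| epsilon | 10.0 | 22.7 | 74.2 |

(scatter of a reading: 0.5 percentage points)

- in the second phase: reagent in the second phase; everything else is in the first
- charges count per volume of the first phase; a concentration in a rate is the amount of a species over the volume of its own phase; every rate counts per litre of the first phase
- what was read earlier has a scatter of 0.5 percentage points, one standard deviation
- on the list of suspects stand: 2 reagent in the reaction phase -> homo dimer; reagent in the reaction phase + target -> over-reacted product; reagent in the reaction phase <-> reagent in the second phase; substrate + reagent in the reaction phase -> target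
- the earlier runs hold the two phases in the same ratio of volumes as the flask asked about

- south-west: doubling the transfer coefficient of the reagent in the second phase, all else as stated
- south: doubling the amount of reagent in the second phase, all else as stated

1. amount of target at 8.0 min, in percent of the substrate charged
2. the change that raises the amount of target at 8.0 min, in percent of the substrate charged most ("none" if none brings more than 2 percentage points) (south-west / south / none)
3. amount of target at 8.0 min, in percent of the substrate charged, after south-west

We count turnovers instead: g is the fraction of the charge that has become target per minute, taken from each run's last reading.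

| run | charge | g |
|---|---|---|
| beta | 0.34 M | 0.0176 min⁻¹ |
| epsilon | 0.51 M | 0.0227 min⁻¹ |

Your hunch gives 28.2% at 8.0 min. But from beta to epsilon the charge rose by a factor of 1.50 and g by only 1.29. So between these two runs g went as the charge to the power 0.628, the turnover exponent, read from two readings with a scatter of 0.5 percentage points. Carried up from epsilon, it gives this flask a g of 0.0272 min⁻¹, so our number is 21.8%.

The forecast says 23%, between 20.5% and 26%, which is higher than ours. It gives 29% after south-west and picks south: “Doubling the reagent scales the rate almost linearly”.

The flask gives 22.8%, with 74% of its substrate still there at 8.0 min. The best change is south, which gains 11 points, more than south-west; south-west reaches 24.1%, a gain of 1.3 points, less than the 2 points margin.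

    2 reagent in the reaction phase → homo dimer (k = 0.00102 M⁻¹ s⁻¹)
    reagent in the reaction phase + target → over-reacted product (k = 0.00145 M⁻¹ s⁻¹)
    reagent in the reaction phase ⇌ reagent in the second phase, rate k3*([reagent in the reaction phase] - [reagent in the second phase]/K3) per volume of the first phase (partition coefficient = 0.326, kL = 0.00304 s⁻¹)
    substrate + reagent in the reaction phase → target (k = 0.00181 M⁻¹ s⁻¹)

Take the neighbouring flask, with 0.41 M of substrate and the same equivalents and time. Carried up from beta, the exponent gives it a g of 0.0198 min⁻¹, so we count 15.8%. The neighbouring flask holds 16.8% target, with 82% of its substrate left.

Readings and results stem from a simulated flask with made-up constants.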